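At the last reading of the oak flask, 8.00 min, 51.8% of the substrates charged is not left-handed product, and anyone repeating the run needs to know how much of that leftover can still come over.

common to all: left-handed substrate 0.37 M; right-handed substrate 0.37 M; coupling partner 0.814 M; free catalyst 0.18 mM; racemization catalyst 9.3 mM

| flask | temperature | remark | time |
|---|---|---|---|
| oak | 100 °C | the very flask that is asked about, followed so far |  |
| larch | 95 °C | run made earlier |  |
| flask | 100 °C |  | 12 min |

| run | time / min | left-handed product / % |
|---|---|---|
| oak | 0.500 | 10.8 |
| oak | 1.00 | 18.7 |
| oak | 1.50 | 23.8 |
| oak | 2.50 | 33.0 |
| oak | 4.00 | 39.8 |
| oak | 8.00 | 48.2 |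
| larch | 0.500 | 9.6 |
| larch | 1.00 | 16.4 |
| larch | 1.50 | 22.0 |
| larch | 2.50 | 29.8 |
| larch | 4.00 | 38.2 |
| larch | 8.00 | 48.6 |

(readings scatter by 0.5 percentage points)

- free catalyst is single-handed; left-handed substrate and right-handed substrate are mirror images of each other, charged as a racemate, each of them at the stated concentration
- left-handed product taken out counts as made
- the analysis behind the earlier runs scatters by 0.5 percentage points, standard deviation
- "the catalyst" is free catalyst with its forms; racemization catalyst is a second catalyst
- additions bring no volume worth counting

- north: at 12 min add free catalyst, 50.0% of the amount charged, then wait 6.0 min
- north-east: change nothing and wait 6.0 min more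
- south: at 12 min raise the temperature by 10 K, then wait 6.0 min
- west: at 12 min take out 90% of the left-handed product then present, then wait 6.0 min
- north-west: at 12 min add coupling partner, 50.0% of the amount charged, then wait 6.0 min

- left-handed product, in percent of the left-handed substrate and right-handed substrate together first charged, at 12 min
- the remedy with the largest gain of left-handed product, or "none" below 2 percentage points (north / north-east / south / west / north-west / none)
- left-handed product present, with what was taken out counted in, in percent of the left-handed substrate and right-handed substrate together first charged, after south
- left-handed product present, with what was taken out counted in, in percent of the left-handed substrate and right-handed substrate together first charged, after north-west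

I reach the number at 12 min by two ways from the oak readings. The first takes a first-order approach from nothing through the readings at 4.00 min and 8.00 min, which gives an end value of 50.4% and 50.0% at 12 min. The second takes a rate that falls with the square of what is left, so the reciprocal of the yield is a straight line in the reciprocal of time. Through the readings at 1.00 min and 8.00 min, the slope is 3.74 min, the end value 62.2%, and the yield at 12 min 52.1%.

The two part, so I ask the reading at 0.500 min, which neither way used. It stands at 10.8%. The first way says 8.91% and the second 11.0%, against a scatter of 0.5 percentage points. The first way cheats, and I commit to 52.1%.

The end value of the second way stands higher than the 50.0% that left-handed substrate makes of the charge, so I read right-handed substrate as crossing over by racemization. I take coupling partner as the limiting reagent and read the end value as the point where it is gone. That gives the partner yield, the left-handed product won per coupling partner charged, 0.566. By it, I reckon 16.2% of the partner left at 12 min, so I choose north-west, which adds coupling partner.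

The forecast says 50.8% (range 49.5% to 52.5%), 54% after south, 55.5% after north-west, and picks north: “Adding catalyst restores activity regardless of the partner order”.

The flask gives 52.2% at 12 min.

    coupling partner + free catalyst + left-handed substrate → free catalyst + left-handed product (k = 58.0 L² mol⁻² s⁻¹, Ea = 35.0 kJ mol⁻¹)
    coupling partner + free catalyst + right-handed substrate → free catalyst + right-handed product (k = 20.0 L² mol⁻² s⁻¹, Ea = 49.0 kJ mol⁻¹)
    left-handed substrate + racemization catalyst ⇌ right-handed substrate + racemization catalyst, rate k3*[racemization catalyst]*[left-handed substrate] forward; the back reaction follows from the equilibrium constant (k = 6.60 L mol⁻¹ s⁻¹, Ea = 49.0 kJ mol⁻¹)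
    left-handed product ⇌ right-handed product (k = 1.50 × 10⁻⁴ s⁻¹, Ea = 103 kJ mol⁻¹)
    2 coupling partner → homo dimer (k = 0.00110 L mol⁻¹ s⁻¹, Ea = 87.0 kJ mol⁻¹)
    (constants at 100 °C)

North-west gains 9.8 points and ends at 62.0%, while south ends at 52.8%. Put through the partner yield, 52.2% means 16.1% of the partner left, and the flask holds 12.8%. On the same recipe with 0.20 M of coupling partner, 4.3% of it left at 12 min, the yield reckons 14.6%, and that flask holds 17.4% of left-handed product.

The runs come from a simulation from invented constants, noise included.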